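**Retrosynthetic overview**

- Feature: ring A is a pentasubstituted benzene in which the C–OMe and C–OH carbons are para and the diaryl ether oxygen sits on the carbon next to C–OH. A 3‑aryloxy‑4‑oxy‑4‑vinylcyclobutenone delivers exactly this pattern on ring expansion, with the two para oxygens already differentiated.
- Late stage: the target goes back through O–Si cleavage, O‑methylation and two C–Br bonds ortho to the single free phenol of 4‑silyloxy‑3‑(2,4‑dibromophenoxy)phenol.
- Key disconnection: ring A, the only ring built (ring B is bought as 2,4‑dibromophenol), arises by 4π opening and 6π closure of a 4‑vinyl‑4‑silyloxy‑3‑aryloxycyclobutenone. The new C–C bond joins the ketene carbon to the vinyl terminus.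
- The cyclobutenone comes from semisquaric acid: chloride, vinylogous aryl ester, vinyl Grignard addition at the ketone next to the aryloxy carbon, O‑silylation.

Key step: step 5

Remark: the target has no stereocentre, so no enantiocontrol is needed; cyclobutenones 6 and 7 are racemic and their one stereocentre is lost on aromatisation. Semisquaric acid is taken as purchasable.

**Route**

Step 1
Reactants: 1 semisquaric acid (3‑hydroxycyclobut‑3‑ene‑1,2‑dione)
Product: 2 3‑chlorocyclobut‑3‑ene‑1,2‑dione (semisquaric chloride)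
Conditions: (COCl)2 (1.2 equiv), cat. DMF, CH2Cl2, 0 °C → rt; volatiles removed, residue used directly
Reagents that add atoms: oxalyl chloride, ClC(=O)C(=O)Cl
Why: The enolic OH of this vinylogous carboxylic acid is exchanged for chloride by Vilsmeier‑type activation, the standard acid‑chloride formation applied to squaric‑type acids.

Step 2
Reactants: 2 3‑chlorocyclobut‑3‑ene‑1,2‑dione; 3 2,4‑dibromophenol
Product: 4 3‑(2,4‑dibromophenoxy)cyclobut‑3‑ene‑1,2‑dione
Conditions: 2,6‑lutidine (1.1 equiv), CH2Cl2, −78 → 0 °C; anhydrous work‑up (filtration through a short silica pad)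
Reagents that add atoms: none
Why: The phenol oxygen displaces chloride at C3 by addition–elimination on the vinylogous acid chloride (vinylogous esterification), and the hindered, non‑nucleophilic base only takes up HCl and does not add to the dione.

Step 3
Reactants: 4 3‑(2,4‑dibromophenoxy)cyclobut‑3‑ene‑1,2‑dione; 5 vinylmagnesium bromide
Product: 6 rac‑3‑(2,4‑dibromophenoxy)‑4‑ethenyl‑4‑hydroxycyclobut‑2‑en‑1‑one
Conditions: 5 (1.05 equiv, 1 M in THF) added slowly, THF, −78 °C; sat. aq NH4Cl at −78 °C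
Reagents that add atoms: none
Why: Grignard 1,2‑addition should go to the C2 ketone next to the aryloxy carbon, because the other carbonyl is a vinylogous ester deactivated by the ether oxygen; the vinyl Grignard does not undergo Br/Mg exchange at −78 °C, and the new tertiary carbinol stereocentre is formed racemic and is destroyed in step 5.

Step 4
Reactants: 6 rac‑3‑(2,4‑dibromophenoxy)‑4‑ethenyl‑4‑hydroxycyclobut‑2‑en‑1‑one
Product: 7 rac‑4‑(tert‑butyldimethylsilyloxy)‑3‑(2,4‑dibromophenoxy)‑4‑ethenylcyclobut‑2‑en‑1‑one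
Conditions: TBSOTf (1.3 equiv), 2,6‑lutidine (2 equiv), CH2Cl2, −78 → 0 °C
Reagents that add atoms: tert‑butyldimethylsilyl triflate, CC(C)(C)[Si](C)(C)OS(=O)(=O)C(F)(F)F
Why: A silyl triflate with a hindered pyridine base is the standard O‑silylation for a crowded tertiary alcohol, and the cold, buffered conditions spare the vinylogous aryl ester.

Step 5
Reactants: 7 rac‑4‑(tert‑butyldimethylsilyloxy)‑3‑(2,4‑dibromophenoxy)‑4‑ethenylcyclobut‑2‑en‑1‑one
Product: 10 4‑(tert‑butyldimethylsilyloxy)‑3‑(2,4‑dibromophenoxy)phenol, via dienylketene 8 (not isolated), via cyclohexa‑2,4‑dienone 9 (not isolated)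
Conditions: degassed toluene (0.02 M), 110 °C, Ar
Reagents that add atoms: none
Why: Heating opens the cyclobutenone by conrotatory 4π electrocyclic cleavage of the C1–C4 bond to the (3Z)‑dienylketene 8. Disrotatory 6π electrocyclisation then joins the ketene carbon to the vinyl CH2 terminus, closing the six‑membered carbocycle (ring A) as cyclohexa‑2,4‑dienone 9, and enolisation aromatises it to 10. The closest known reaction is the Moore rearrangement of 4‑alkenyl‑4‑hydroxy or 4‑silyloxy 3‑alkoxycyclobutenones to hydroquinones and their monoethers; the C3 aryloxy group is a spectator of the same electronic type. No stereocentre is formed and the carbinol stereocentre of 7 becomes sp2. The step needs outward rotation of the C4 oxygen (torquoselectivity), which the silyloxy donor secures and which places the vinyl group inward, cis to the ketene, as closure requires; high dilution and the absence of nucleophiles keep the ketene from intermolecular capture. The ketene carbonyl emerges as the free phenol and the carbinol oxygen keeps silicon, so the para oxygens are differentiated by construction.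

Step 6
Reactants: 10 4‑(tert‑butyldimethylsilyloxy)‑3‑(2,4‑dibromophenoxy)phenol
Product: 12 2,6‑dibromo‑4‑(tert‑butyldimethylsilyloxy)‑3‑(2,4‑dibromophenoxy)phenol, via monobromophenol 11 (not isolated)
Conditions: NBS (2.05 equiv), i‑Pr2NH (10 mol %), CH2Cl2, 0 °C, dark
Reagents that add atoms: N‑bromosuccinimide, O=C1CCC(=O)N1Br
Why: Amine‑catalysed electrophilic ortho‑bromination of a phenol; the free OH (para position blocked) directs to both ortho carbons, the aryloxy group reinforces them (one ortho, one para to it), and the dibromophenoxy ring is deactivated, the less hindered ortho carbon being expected to react first (11).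

Step 7
Reactants: 12 2,6‑dibromo‑4‑(tert‑butyldimethylsilyloxy)‑3‑(2,4‑dibromophenoxy)phenol
Product: 13 tert‑butyl[3,5‑dibromo‑2‑(2,4‑dibromophenoxy)‑4‑methoxyphenoxy]dimethylsilane
Conditions: MeI (3 equiv), K2CO3 (1.5 equiv), dry acetone, rt
Reagents that add atoms: iodomethane, CI
Why: Williamson O‑methylation of an acidic 2,6‑dibromophenol goes with a mild carbonate base, and anhydrous conditions should leave the aryl silyl ether in place.

Step 8
Reactants: 13 tert‑butyl[3,5‑dibromo‑2‑(2,4‑dibromophenoxy)‑4‑methoxyphenoxy]dimethylsilane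
Product: 14 3,5‑dibromo‑2‑(2,4‑dibromophenoxy)‑4‑methoxyphenol (target)
Conditions: TBAF (1.1 equiv), AcOH (1.1 equiv), THF, 0 °C
Reagents that add atoms: none
Why: Fluoride cleaves the aryl O–Si bond (driven by Si–F bond formation) under acetic acid buffering, leaving the aryl bromides, the methyl ether and the diaryl ether untouched.

**Compound list**

1 | semisquaric acid (3‑hydroxycyclobut‑3‑ene‑1,2‑dione) | O=C1C=C(O)C1=O | starting material
2 | 3‑chlorocyclobut‑3‑ene‑1,2‑dione | O=C1C=C(Cl)C1=O | intermediate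
3 | 2,4‑dibromophenol | Oc1ccc(Br)cc1Br | starting material
4 | 3‑(2,4‑dibromophenoxy)cyclobut‑3‑ene‑1,2‑dione | O=C1C=C(Oc2ccc(Br)cc2Br)C1=O | intermediate
5 | vinylmagnesium bromide | C=C[Mg]Br | starting material
6 | rac‑3‑(2,4‑dibromophenoxy)‑4‑ethenyl‑4‑hydroxycyclobut‑2‑en‑1‑one | O=C1C=C(Oc2ccc(Br)cc2Br)C1(O)C=C | intermediate
7 | rac‑4‑(tert‑butyldimethylsilyloxy)‑3‑(2,4‑dibromophenoxy)‑4‑ethenylcyclobut‑2‑en‑1‑one | O=C1C=C(Oc2ccc(Br)cc2Br)C1(O[Si](C)(C)C(C)(C)C)C=C | intermediate
8 | (3Z)‑4‑(tert‑butyldimethylsilyloxy)‑3‑(2,4‑dibromophenoxy)hexa‑1,3,5‑trien‑1‑one (dienylketene) | O=C=C/C(Oc1ccc(Br)cc1Br)=C(/O[Si](C)(C)C(C)(C)C)C=C | intermediate (not isolated)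
9 | 4‑(tert‑butyldimethylsilyloxy)‑3‑(2,4‑dibromophenoxy)cyclohexa‑2,4‑dien‑1‑one | O=C1C=C(Oc2ccc(Br)cc2Br)C(O[Si](C)(C)C(C)(C)C)=CC1 | intermediate (not isolated)
10 | 4‑(tert‑butyldimethylsilyloxy)‑3‑(2,4‑dibromophenoxy)phenol | Oc1ccc(O[Si](C)(C)C(C)(C)C)c(Oc2ccc(Br)cc2Br)c1 | intermediate
11 | 2‑bromo‑4‑(tert‑butyldimethylsilyloxy)‑5‑(2,4‑dibromophenoxy)phenol | Oc1cc(Oc2ccc(Br)cc2Br)c(O[Si](C)(C)C(C)(C)C)cc1Br | intermediate (not isolated)
12 | 2,6‑dibromo‑4‑(tert‑butyldimethylsilyloxy)‑3‑(2,4‑dibromophenoxy)phenol | Oc1c(Br)cc(O[Si](C)(C)C(C)(C)C)c(Oc2ccc(Br)cc2Br)c1Br | intermediate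
13 | tert‑butyl[3,5‑dibromo‑2‑(2,4‑dibromophenoxy)‑4‑methoxyphenoxy]dimethylsilane | COc1c(Br)cc(O[Si](C)(C)C(C)(C)C)c(Oc2ccc(Br)cc2Br)c1Br | intermediate
14 | 3,5‑dibromo‑2‑(2,4‑dibromophenoxy)‑4‑methoxyphenol | COc1c(Br)cc(O)c(Oc2ccc(Br)cc2Br)c1Br | target

**Step count**

Total steps: 8. Longest linear sequence: 8 steps (from semisquaric acid 1).

**Steps most likely to fail, with fallbacks**

Step 3. Process at risk: the Grignard reagent may attack C3 of the vinylogous aryl ester and expel 2,4‑dibromophenoxide, or add a second time, instead of stopping after 1,2‑addition at the C2 ketone. The fallback introduces the aryloxy group after the C–C bond is made.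
- Setting out from chloride 2, allyl alcohol and 2,6‑lutidine (CH2Cl2, −78 → 0 °C) would give 3‑(allyloxy)cyclobut‑3‑ene‑1,2‑dione F1. This is an alkyl semisquarate, a class that takes organometallic reagents at the ketone next to the alkoxy carbon.
- Vinylmagnesium bromide 5 (THF, −78 °C) would give rac‑3‑(allyloxy)‑4‑ethenyl‑4‑hydroxycyclobut‑2‑en‑1‑one F2, and TBSOTf/2,6‑lutidine its silyl ether rac‑3‑(allyloxy)‑4‑(tert‑butyldimethylsilyloxy)‑4‑ethenylcyclobut‑2‑en‑1‑one F3.
- Pd(PPh3)4 with HCO2H/Et3N (THF, rt) would remove the allyl group to give the vinylogous acid rac‑4‑(tert‑butyldimethylsilyloxy)‑4‑ethenyl‑3‑hydroxycyclobut‑2‑en‑1‑one F4. Its C1 and C3 oxygens are equivalent by tautomerism, so activation raises no regiochemical question.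
- Oxalyl chloride/cat. DMF would convert it into rac‑3‑chloro‑4‑(tert‑butyldimethylsilyloxy)‑4‑ethenylcyclobut‑2‑en‑1‑one F5. 2,4‑Dibromophenol 3 with i‑Pr2NEt (CH2Cl2, 0 °C) would then displace chloride by addition–elimination, coming back to the route at 7.

Step 5. Process at risk: the dienylketene may be captured before it cyclises (by the phenol already formed, giving aryl esters and oligomers), or ring opening may need temperatures at which the vinylogous aryl ester decomposes. The fallback buys ring A, makes the diaryl ether by SNAr and installs the second oxygen by Baeyer–Villiger oxidation.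
- Setting out from 2,4‑dibromophenol 3, SNAr on 4‑(benzyloxy)‑2‑fluorobenzaldehyde (K2CO3, DMF, 110 °C) would give 4‑(benzyloxy)‑2‑(2,4‑dibromophenoxy)benzaldehyde F6.
- mCPBA (CH2Cl2, rt) would give 4‑(benzyloxy)‑2‑(2,4‑dibromophenoxy)phenyl formate F7, which K2CO3/MeOH would cleave to 4‑(benzyloxy)‑2‑(2,4‑dibromophenoxy)phenol F8.
- TBSCl/imidazole (DMF) would silylate the phenol next to the aryloxy group to give tert‑butyl[4‑(benzyloxy)‑2‑(2,4‑dibromophenoxy)phenoxy]dimethylsilane F9.
- BCl3/pentamethylbenzene (CH2Cl2, −78 °C; hydrogenolysis is avoided because of the aryl bromides) would remove the benzyl group, coming back to the route at 10.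

Step 6. Process at risk: the bromine source may oxidise the para‑silyloxyphenol to the quinone, or the second bromination at the crowded carbon between OH and OAr may stall so that bromine enters the dibromophenoxy ring. The fallback installs the hindered bromine before ring A exists.
- Setting out from 7, NBS (CH2Cl2, 0 °C) would brominate the nucleophilic C2 of the vinylogous ester to give rac‑2‑bromo‑4‑(tert‑butyldimethylsilyloxy)‑3‑(2,4‑dibromophenoxy)‑4‑ethenylcyclobut‑2‑en‑1‑one F10.
- Thermolysis as in step 5 would pass through (3Z)‑2‑bromo‑4‑(tert‑butyldimethylsilyloxy)‑3‑(2,4‑dibromophenoxy)hexa‑1,3,5‑trien‑1‑one F11 and 2‑bromo‑4‑(tert‑butyldimethylsilyloxy)‑3‑(2,4‑dibromophenoxy)cyclohexa‑2,4‑dien‑1‑one F12 (neither isolated). It would carry the bromine into the position between OH and OAr, giving 2‑bromo‑4‑(tert‑butyldimethylsilyloxy)‑3‑(2,4‑dibromophenoxy)phenol F13.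
- One equivalent of NBS would then brominate the remaining, unhindered ortho position, coming back to the route at 12.

**Further compounds**

F1 | step 3 | 3‑(allyloxy)cyclobut‑3‑ene‑1,2‑dione | C=CCOC1=CC(=O)C1=O
F2 | step 3 | rac‑3‑(allyloxy)‑4‑ethenyl‑4‑hydroxycyclobut‑2‑en‑1‑one | C=CCOC1=CC(=O)C1(O)C=C
F3 | step 3 | rac‑3‑(allyloxy)‑4‑(tert‑butyldimethylsilyloxy)‑4‑ethenylcyclobut‑2‑en‑1‑one | C=CCOC1=CC(=O)C1(O[Si](C)(C)C(C)(C)C)C=C
F4 | step 3 | rac‑4‑(tert‑butyldimethylsilyloxy)‑4‑ethenyl‑3‑hydroxycyclobut‑2‑en‑1‑one | O=C1C=C(O)C1(O[Si](C)(C)C(C)(C)C)C=C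
F5 | step 3 | rac‑3‑chloro‑4‑(tert‑butyldimethylsilyloxy)‑4‑ethenylcyclobut‑2‑en‑1‑one | O=C1C=C(Cl)C1(O[Si](C)(C)C(C)(C)C)C=C
F6 | step 5 | 4‑(benzyloxy)‑2‑(2,4‑dibromophenoxy)benzaldehyde | O=Cc1ccc(OCc2ccccc2)cc1Oc1ccc(Br)cc1Br
F7 | step 5 | 4‑(benzyloxy)‑2‑(2,4‑dibromophenoxy)phenyl formate | O=COc1ccc(OCc2ccccc2)cc1Oc1ccc(Br)cc1Br
F8 | step 5 | 4‑(benzyloxy)‑2‑(2,4‑dibromophenoxy)phenol | Oc1ccc(OCc2ccccc2)cc1Oc1ccc(Br)cc1Br
F9 | step 5 | tert‑butyl[4‑(benzyloxy)‑2‑(2,4‑dibromophenoxy)phenoxy]dimethylsilane | CC(C)(C)[Si](C)(C)Oc1ccc(OCc2ccccc2)cc1Oc1ccc(Br)cc1Br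
F10 | step 6 | rac‑2‑bromo‑4‑(tert‑butyldimethylsilyloxy)‑3‑(2,4‑dibromophenoxy)‑4‑ethenylcyclobut‑2‑en‑1‑one | O=C1C(Br)=C(Oc2ccc(Br)cc2Br)C1(O[Si](C)(C)C(C)(C)C)C=C
F11 | step 6 | (3Z)‑2‑bromo‑4‑(tert‑butyldimethylsilyloxy)‑3‑(2,4‑dibromophenoxy)hexa‑1,3,5‑trien‑1‑one | O=C=C(Br)/C(Oc1ccc(Br)cc1Br)=C(/O[Si](C)(C)C(C)(C)C)C=C
F12 | step 6 | 2‑bromo‑4‑(tert‑butyldimethylsilyloxy)‑3‑(2,4‑dibromophenoxy)cyclohexa‑2,4‑dien‑1‑one | O=C1C(Br)=C(Oc2ccc(Br)cc2Br)C(O[Si](C)(C)C(C)(C)C)=CC1
F13 | step 6 | 2‑bromo‑4‑(tert‑butyldimethylsilyloxy)‑3‑(2,4‑dibromophenoxy)phenol | Oc1ccc(O[Si](C)(C)C(C)(C)C)c(Oc2ccc(Br)cc2Br)c1Br
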